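At early times in the theta run, the target is 0.539 of the substrate consumed at 0.333 d, and the same ratio reads 0.617 at 4.00 d. I read this lag as a short-lived intermediate held at a quasi-steady state. The late ratio, target per substrate consumed, I call the final share. With another charge, the eta run reads 0.612 at 3.00 d.

| flask | substrate | reagent | remark | time |
|---|---|---|---|---|
| zeta | 0.20 M | 0.20 M | run made earlier |  |
| theta | 0.20 M | 0.28 M | run made earlier |  |
| alpha | 0.20 M | 0.44 M | run made earlier |  |
| eta | 0.30 M | 0.20 M | run made earlier |  |
| amber | 0.20 M | 0.200 M (fed, over 1.50 d) | all but reagent at the start; reagent goes in evenly over 1.50 d, the run ends at 3.0 d | 3.0 d |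
| teal | 0.20 M (fed, over 1.50 d) | 0.200 M | a stirred flask in which substrate is dosed at a steady rate over 1.50 d without added volume, worked up at 3.0 d | 3.0 d |
| red | 0.20 M | 0.200 M | everything together in a closed stirred flask, run for 3.0 d | 3.0 d |
| violet | 0.20 M | 0.200 M | a single well-mixed tank run continuously and read at steady state, 3.0 d in it on average |  |

zeta run (percent of the substrate charged)

| time / h | target / % | substrate / % |
|---|---|---|
| 8.00 | 18.9 | 62.0 |
| 15.0 | 29.0 | 47.3 |
| 25.0 | 39.9 | 34.2 |
| 30.0 | 40.8 | 32.3 |
| 40.0 | 44.9 | 25.0 |

theta run (percent of the substrate charged)

| time / d | target / % | substrate / % |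
|---|---|---|
| 0.333 | 25.8 | 52.1 |
| 0.833 | 43.4 | 28.3 |
| 1.67 | 54.7 | 12.1 |
| 2.50 | 58.3 | 6.2 |
| 4.00 | 60.2 | 2.4 |

alpha run (percent of the substrate charged)

| time / d | target / % | substrate / % |
|---|---|---|
| 0.625 | 49.9 | 16.0 |
| 1.25 | 57.0 | 3.5 |
| 2.00 | 61.8 | 1.4 |
| 3.00 | 61.3 | 1.6 |
| 4.00 | 62.6 | 0.5 |

eta run (percent of the substrate charged)

| time / d | target / % | substrate / % |
|---|---|---|
| 0.625 | 25.7 | 53.5 |
| 1.25 | 34.2 | 43.4 |
| 2.00 | 38.8 | 36.1 |
| 3.00 | 41.3 | 32.5 |
| 4.00 | 40.0 | 33.4 |

(standard deviation of a reading: 1 percentage point)

- the stated concentrations are those of everything mixed, before any reaction; amounts are the same in each set-up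
- the numbers in the tables scatter with a standard deviation of 1 percentage point
- the feed brings no volume worth counting
- the earlier runs were made in a closed, stirred flask

* the set-up with the highest amount of target at the outlet or at the end, in percent of the substrate put in ("none" if the first two lie within 2 percentage points) (amber / teal / red / violet / none)
* amount of target at the outlet or at the end, in percent of the substrate put in, amber
* amount of target at the outlet or at the end, in percent of the substrate put in, teal
* amount of target at the outlet or at the end, in percent of the substrate put in, red
* amount of target at the outlet or at the end, in percent of the substrate put in, violet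

So I reckon the target as the final share times the fraction consumed. The zeta run has red's charge, and the inverse of its fraction left rises from one in a straight line. Its last reading, carried to 3.0 d, gives a rise of 5.40. Red then keeps 0.156 of its substrate and gives 52.0 % target by my reckoning. Violet's steady-state balance keeps 0.348 and gives 40.2 %.

The forecast stands lower than my reckoning on both, at 51.8 % for red and 38.8 % for violet, with 48.3 % for amber and 48.3 % for teal. It names red as best, on the ground that “yield simply follows conversion”.

The flask gives 51.4 % in red, 48.4 % in teal, 47.9 % in amber and 39.3 % in violet, so red is best, and each value lies inside the forecast's range.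

    substrate + reagent → intermediate + released group (k = 0.00585 M⁻¹ min⁻¹)
    intermediate → target (k = 0.00693 min⁻¹)
    substrate + intermediate → side product A (k = 0.00156 M⁻¹ min⁻¹)
    intermediate → side product B (k = 0.00404 min⁻¹)

Red has not come to rest at 3.0 d: 15.8 % of its substrate still stands. The final share puts 9.75 % of the charge as target still to come from that substrate. At 30.0 d red gives 60.7 %, a rise of 9.3 percentage points. Teal, ending at 48.4 %, stands 13 points below the final share of the whole charge, and at 30.0 d it gives 61.1 %. Amber gives 47.9 % at 3.0 d and 60.6 % at 30.0 d.

(The data were computed on assumed constants; noise was put on by code.)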